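**Retrosynthetic overview**
- Locants used throughout: tetralin C1 carries the aryl group, C2 and C3 the CH2OH groups, C4 is CH2, ring A carries 6-OH and 7-OMe.
- The target comes from LiAlH4 reduction of a trans,trans tetralin-2-carboxylate with a C3 CH2OPiv group; C2 is set by base epimerisation and C1 by syn-hydrogenation of a 1-aryl-3,4-dihydronaphthalene anti to the C3 group.
- Ring B, the only ring formed (both arenes are bought), closes by intramolecular aldol condensation of a tert-butyl ester enolate (C2) onto an ortho diaryl ketone (C1).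
- The diaryl ketone comes from a carbonylative Suzuki coupling of a ring A aryl iodide (carrying the C4–C3–C2 chain), CO and the pendant arylboronic acid.
- The aryl iodide comes from Evans alkylation of a succinate imide with a 2-iodobenzyl bromide, which sets C3.

Assumption: the SMILES is taken exactly as drawn, i.e. the (1S,2R,3R) all-trans 6-hydroxy-7-methoxy tetralin (ring A hydroxy and methoxy swapped relative to isolariciresinol), and benzyl alcohol 1 is bought as such.

**Step 1**
Reactants: 1 [3-(benzyloxy)-4-methoxyphenyl]methanol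
Product: 2 [5-(benzyloxy)-2-iodo-4-methoxyphenyl]methanol
Conditions: I2, CF3CO2Ag, CHCl3, 0 °C → rt
Reagents that add atoms: iodine (II)
Why: Electrophilic aromatic iodination goes para to the benzyloxy group and ortho to the CH2OH group, the position that becomes C8a.

**Step 2**
Reactants: 2 [5-(benzyloxy)-2-iodo-4-methoxyphenyl]methanol
Product: 3 1-(benzyloxy)-5-(bromomethyl)-4-iodo-2-methoxybenzene
Conditions: PBr3, CH2Cl2, 0 °C
Reagents that add atoms: phosphorus tribromide (BrP(Br)Br)
Why: The electron-rich benzylic alcohol is converted to the bromide by PBr3 through a phosphite ester and bromide substitution.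

**Step 3**
Reactants: 4 succinic anhydride
Product: 5 4-tert-butoxy-4-oxobutanoic acid (mono-tert-butyl succinate)
Conditions: t-BuOH, N-hydroxysuccinimide (cat.), DMAP (cat.), Et3N (cat.), toluene, reflux
Reagents that add atoms: tert-butanol (CC(C)(C)O)
Why: Nucleophile-catalysed ring-opening alcoholysis of the cyclic anhydride gives the half ester.

**Step 4**
Reactants: 5 4-tert-butoxy-4-oxobutanoic acid; 6 (R)-4-benzyl-1,3-oxazolidin-2-one
Product: 8 tert-butyl 4-[(4R)-4-benzyl-2-oxo-1,3-oxazolidin-3-yl]-4-oxobutanoate, via mixed pivalic anhydride 7 (not isolated)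
Conditions: PivCl, Et3N, THF, −20 °C; then LiCl, 6, −20 °C → rt
Reagents that add atoms: none
Why: N-acylation of the oxazolidinone through the mixed anhydride, which is attacked at the less hindered succinyl carbonyl.

**Step 5**
Reactants: 8 tert-butyl 4-[(4R)-4-benzyl-2-oxo-1,3-oxazolidin-3-yl]-4-oxobutanoate; 3 1-(benzyloxy)-5-(bromomethyl)-4-iodo-2-methoxybenzene
Product: 10 tert-butyl (3R)-4-[(4R)-4-benzyl-2-oxo-1,3-oxazolidin-3-yl]-3-{[5-(benzyloxy)-2-iodo-4-methoxyphenyl]methyl}-4-oxobutanoate, via sodium Z-enolate 9 (not isolated)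
Conditions: NaN(SiMe3)2, THF, −78 °C; then 3, −78 → −40 °C
Reagents that add atoms: none
Why: Evans asymmetric alkylation: the imide (not the tert-butyl ester) is enolised to the chelated Z-enolate, and the benzyl bromide attacks the face away from the auxiliary benzyl group, setting C3 as R.

**Step 6**
Reactants: 10 alkylated imide
Product: 11 tert-butyl (3R)-4-[5-(benzyloxy)-2-iodo-4-methoxyphenyl]-3-(hydroxymethyl)butanoate
Conditions: LiBH4, H2O (1.1 equiv), Et2O, 0 °C
Reagents that add atoms: none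
Why: Chemoselective borohydride reduction of the activated imide carbonyl releases the auxiliary and leaves the tert-butyl ester and the aryl iodide intact; C3 is not enolisable afterwards.

**Step 7**
Reactants: 11 hydroxy ester
Product: 12 tert-butyl (3R)-4-[5-(benzyloxy)-2-iodo-4-methoxyphenyl]-3-[(pivaloyloxy)methyl]butanoate
Conditions: PivCl, pyridine, DMAP (cat.), CH2Cl2, 0 °C → rt
Reagents that add atoms: pivaloyl chloride (CC(C)(C)C(=O)Cl)
Why: O-acylation under mild base blocks lactonisation; the pivalate has no α-hydrogen, survives base, and is removed later by LiAlH4.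

**Step 8**
Reactants: 13 guaiacol (2-methoxyphenol)
Product: 14 4-bromo-2-methoxyphenol
Conditions: NBS, MeCN, 0 °C → rt
Reagents that add atoms: N-bromosuccinimide (O=C1CCC(=O)N1Br)
Why: Electrophilic aromatic bromination is directed para to the free phenol.

**Step 9**
Reactants: 14 4-bromo-2-methoxyphenol
Product: 15 1-(benzyloxy)-4-bromo-2-methoxybenzene
Conditions: BnBr, K2CO3, DMF, rt
Reagents that add atoms: benzyl bromide (BrCc1ccccc1)
Why: Williamson ether synthesis on the phenoxide.

**Step 10**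
Reactants: 15 1-(benzyloxy)-4-bromo-2-methoxybenzene
Product: 18 [4-(benzyloxy)-3-methoxyphenyl]boronic acid, via aryllithium 16 (not isolated), via lithium triisopropoxyborate 17 (not isolated)
Conditions: n-BuLi, THF, −78 °C; B(OiPr)3, −78 °C → rt; 1 M HCl
Reagents that add atoms: triisopropyl borate (CC(C)OB(OC(C)C)OC(C)C); water (O)
Why: Bromine–lithium exchange, borylation of the aryllithium and acidic hydrolysis of the borate give the boronic acid.

**Step 11**
Reactants: 12 aryl iodide pivalate; 18 [4-(benzyloxy)-3-methoxyphenyl]boronic acid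
Product: 19 tert-butyl (3R)-4-{5-(benzyloxy)-2-[4-(benzyloxy)-3-methoxybenzoyl]-4-methoxyphenyl}-3-[(pivaloyloxy)methyl]butanoate
Conditions: CO (1 atm), PdCl2(PPh3)2 (3 mol %), K2CO3, anisole, 80 °C
Reagents that add atoms: carbon monoxide ([C-]#[O+])
Why: Carbonylative Suzuki–Miyaura coupling: oxidative addition of the electron-rich, ortho-substituted iodide to zerovalent palladium, CO insertion, transmetalation and reductive elimination give the diaryl ketone without touching the esters.

**Step 12**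
Reactants: 19 diaryl ketone
Product: 22 tert-butyl (3R)-6-(benzyloxy)-1-[4-(benzyloxy)-3-methoxyphenyl]-7-methoxy-3-[(pivaloyloxy)methyl]-3,4-dihydronaphthalene-2-carboxylate, via lithium ester enolate 20 (not isolated), via tertiary aldol 21 (not isolated)
Conditions: LiN(SiMe3)2, THF, −78 → −20 °C; AcOH; then TsOH·H2O (cat.), CH2Cl2, rt
Reagents that add atoms: none
Why: Intramolecular aldol addition of the only enolisable carbon (C2) to the ortho diaryl ketone closes ring B, and the tertiary bis(alkoxyaryl) carbinol then dehydrates by an E1 path that can only lose the C2 hydrogen, so C3 is untouched.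

**Step 13**
Reactants: 22 dihydronaphthalene ester
Product: 23 tert-butyl (1S,2S,3R)-6-hydroxy-1-(4-hydroxy-3-methoxyphenyl)-7-methoxy-3-[(pivaloyloxy)methyl]-1,2,3,4-tetrahydronaphthalene-2-carboxylate (all-cis)
Conditions: H2 (4 atm), 10% Pd/C, EtOAc/AcOH, rt → 40 °C
Reagents that add atoms: none
Why: Heterogeneous syn-hydrogenation adds to the face opposite the pseudoaxial C3 CH2OPiv group (allylic strain with the C2 ester), setting C1 as S with the aryl cis to the C3 group; the two benzyl ethers are hydrogenolysed in the same operation.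

**Step 14**
Reactants: 23 all-cis ester
Product: 25 tert-butyl (1S,2R,3R)-6-hydroxy-1-(4-hydroxy-3-methoxyphenyl)-7-methoxy-3-[(pivaloyloxy)methyl]-1,2,3,4-tetrahydronaphthalene-2-carboxylate (trans,trans), via tripotassium enolate 24 (not isolated)
Conditions: KOtBu (4 equiv), t-BuOH/THF, 40 °C; then 1 M HCl
Reagents that add atoms: none
Why: Thermodynamic epimerisation α to the ester moves the C2 ester to the equatorial position trans to both neighbours; C1 and C3 carry no acidifying group and stay fixed.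

**Step 15**
Reactants: 25 trans,trans ester
Product: 26 (1S,2R,3R)-1-(4-hydroxy-3-methoxyphenyl)-2,3-bis(hydroxymethyl)-7-methoxy-1,2,3,4-tetrahydronaphthalen-6-ol (target)
Conditions: LiAlH4 (excess), THF, 0 °C → reflux; NaOH(aq) work-up
Reagents that add atoms: none
Why: Hydride reduction converts the tert-butyl ester to the C2 CH2OH and cleaves the pivalate to the C3 CH2OH without affecting any stereocentre.

**Compound list**
1 | [3-(benzyloxy)-4-methoxyphenyl]methanol | COc1ccc(CO)cc1OCc1ccccc1 | starting material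
2 | [5-(benzyloxy)-2-iodo-4-methoxyphenyl]methanol | COc1cc(I)c(CO)cc1OCc1ccccc1 | intermediate
3 | 1-(benzyloxy)-5-(bromomethyl)-4-iodo-2-methoxybenzene | COc1cc(I)c(CBr)cc1OCc1ccccc1 | intermediate
4 | succinic anhydride | O=C1CCC(=O)O1 | starting material
5 | 4-tert-butoxy-4-oxobutanoic acid | CC(C)(C)OC(=O)CCC(=O)O | intermediate
6 | (R)-4-benzyl-1,3-oxazolidin-2-one | O=C1N[C@H](Cc2ccccc2)CO1 | starting material
7 | mixed pivalic anhydride of 5 | CC(C)(C)OC(=O)CCC(=O)OC(=O)C(C)(C)C | intermediate (not isolated)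
8 | tert-butyl 4-[(4R)-4-benzyl-2-oxo-1,3-oxazolidin-3-yl]-4-oxobutanoate | CC(C)(C)OC(=O)CCC(=O)N1[C@H](Cc2ccccc2)COC1=O | intermediate
9 | sodium (Z)-enolate of 8 | CC(C)(C)OC(=O)C/C=C(\[O-])N1[C@H](Cc2ccccc2)COC1=O.[Na+] | intermediate (not isolated)
10 | tert-butyl (3R)-4-[(4R)-4-benzyl-2-oxo-1,3-oxazolidin-3-yl]-3-{[5-(benzyloxy)-2-iodo-4-methoxyphenyl]methyl}-4-oxobutanoate | CC(C)(C)OC(=O)C[C@@H](Cc1cc(OCc2ccccc2)c(OC)cc1I)C(=O)N1[C@H](Cc2ccccc2)COC1=O | intermediate
11 | tert-butyl (3R)-4-[5-(benzyloxy)-2-iodo-4-methoxyphenyl]-3-(hydroxymethyl)butanoate | CC(C)(C)OC(=O)C[C@@H](Cc1cc(OCc2ccccc2)c(OC)cc1I)CO | intermediate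
12 | tert-butyl (3R)-4-[5-(benzyloxy)-2-iodo-4-methoxyphenyl]-3-[(pivaloyloxy)methyl]butanoate | CC(C)(C)OC(=O)C[C@@H](Cc1cc(OCc2ccccc2)c(OC)cc1I)COC(=O)C(C)(C)C | intermediate
13 | guaiacol (2-methoxyphenol) | COc1ccccc1O | starting material
14 | 4-bromo-2-methoxyphenol | COc1cc(Br)ccc1O | intermediate
15 | 1-(benzyloxy)-4-bromo-2-methoxybenzene | COc1cc(Br)ccc1OCc1ccccc1 | intermediate
16 | [4-(benzyloxy)-3-methoxyphenyl]lithium | COc1cc([Li])ccc1OCc1ccccc1 | intermediate (not isolated)
17 | lithium [4-(benzyloxy)-3-methoxyphenyl]tri(isopropoxy)borate | COc1cc([B-](OC(C)C)(OC(C)C)OC(C)C)ccc1OCc1ccccc1.[Li+] | intermediate (not isolated)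
18 | [4-(benzyloxy)-3-methoxyphenyl]boronic acid | COc1cc(B(O)O)ccc1OCc1ccccc1 | intermediate
19 | tert-butyl (3R)-4-{5-(benzyloxy)-2-[4-(benzyloxy)-3-methoxybenzoyl]-4-methoxyphenyl}-3-[(pivaloyloxy)methyl]butanoate | CC(C)(C)OC(=O)C[C@@H](Cc1cc(OCc2ccccc2)c(OC)cc1C(=O)c1ccc(OCc2ccccc2)c(OC)c1)COC(=O)C(C)(C)C | intermediate
20 | lithium ester enolate of 19 | [Li+].[O-]C(OC(C)(C)C)=C[C@@H](Cc1cc(OCc2ccccc2)c(OC)cc1C(=O)c1ccc(OCc2ccccc2)c(OC)c1)COC(=O)C(C)(C)C | intermediate (not isolated)
21 | tert-butyl (3R)-6-(benzyloxy)-1-[4-(benzyloxy)-3-methoxyphenyl]-1-hydroxy-7-methoxy-3-[(pivaloyloxy)methyl]-1,2,3,4-tetrahydronaphthalene-2-carboxylate (C1/C2 epimer mixture) | OC1(c2ccc(OCc3ccccc3)c(OC)c2)c2cc(OC)c(OCc3ccccc3)cc2C[C@@H](COC(=O)C(C)(C)C)C1C(=O)OC(C)(C)C | intermediate (not isolated)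
22 | tert-butyl (3R)-6-(benzyloxy)-1-[4-(benzyloxy)-3-methoxyphenyl]-7-methoxy-3-[(pivaloyloxy)methyl]-3,4-dihydronaphthalene-2-carboxylate | CC(C)(C)OC(=O)C1=C(c2ccc(OCc3ccccc3)c(OC)c2)c2cc(OC)c(OCc3ccccc3)cc2C[C@H]1COC(=O)C(C)(C)C | intermediate
23 | tert-butyl (1S,2S,3R)-6-hydroxy-1-(4-hydroxy-3-methoxyphenyl)-7-methoxy-3-[(pivaloyloxy)methyl]-1,2,3,4-tetrahydronaphthalene-2-carboxylate | COc1cc([C@H]2c3cc(OC)c(O)cc3C[C@@H](COC(=O)C(C)(C)C)[C@H]2C(=O)OC(C)(C)C)ccc1O | intermediate
24 | tripotassium bis(phenoxide) ester enolate of 23 | COc1cc([C@H]2c3cc(OC)c([O-])cc3C[C@@H](COC(=O)C(C)(C)C)C2=C([O-])OC(C)(C)C)ccc1[O-].[K+].[K+].[K+] | intermediate (not isolated)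
25 | tert-butyl (1S,2R,3R)-6-hydroxy-1-(4-hydroxy-3-methoxyphenyl)-7-methoxy-3-[(pivaloyloxy)methyl]-1,2,3,4-tetrahydronaphthalene-2-carboxylate | COc1cc([C@H]2c3cc(OC)c(O)cc3C[C@@H](COC(=O)C(C)(C)C)[C@@H]2C(=O)OC(C)(C)C)ccc1O | intermediate
26 | (1S,2R,3R)-1-(4-hydroxy-3-methoxyphenyl)-2,3-bis(hydroxymethyl)-7-methoxy-1,2,3,4-tetrahydronaphthalen-6-ol | COc1cc([C@H]2c3cc(OC)c(O)cc3C[C@@H](CO)[C@@H]2CO)ccc1O | target

**Step count**
Total: 15 steps.
Longest linear sequence: 10 steps (1 → 2 → 3 → 10 → 11 → 12 → 19 → 22 → 23 → 25 → 26). The branch from 4 is equally long, and the boronic acid branch from 13 reaches the target in 8 steps.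

**Steps most likely to fail, with fallbacks**

Step 11 (carbonylative coupling; direct biaryl coupling or slow CO insertion may compete). The fallback sets out from iodide 12 and reverses the polarity without CO gas. Miyaura borylation (B2pin2, PdCl2(dppf), KOAc, dioxane, 80 °C) gives tert-butyl (3R)-4-[5-(benzyloxy)-4-methoxy-2-(4,4,5,5-tetramethyl-1,3,2-dioxaborolan-2-yl)phenyl]-3-[(pivaloyloxy)methyl]butanoate F1. This is joined under anhydrous acyl Suzuki conditions (Pd(PPh3)4, Cs2CO3, toluene, 100 °C) with 4-(benzyloxy)-3-methoxybenzoyl chloride F2, made from the commercial acid with (COCl)2 and catalytic DMF. The sequence comes back to the route at ketone 19.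

Step 12 (lithium enolate aldol; incomplete enolisation, retro-aldol on warming or attack on the pivalate are the risks). The fallback sets out from 19 and separates enolate formation from ring closure. Internal-quench silylation (LiN(SiMe3)2, Me3SiCl, THF, −78 °C) gives the tert-butyl trimethylsilyl ketene acetal of 19 F3. An intramolecular Mukaiyama aldol onto the diaryl ketone (BF3·OEt2, CH2Cl2, −78 → 0 °C), with loss of trimethylsilanol from the tertiary silyl ether, comes back to the route at 22.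

Step 13 (hydrogenation of a tetrasubstituted alkene; low reactivity or poor facial selectivity are the risks). The fallback sets out from 22 and replaces catalytic hydrogenation by a dissolving-metal conjugate reduction (Mg, MeOH/THF, rt) of the β,β-diaryl enoate. C1 is protonated anti to the pseudoaxial C3 group, and KOtBu in t-BuOH/THF then equilibrates C2. This gives tert-butyl (1S,2R,3R)-6-(benzyloxy)-1-[4-(benzyloxy)-3-methoxyphenyl]-7-methoxy-3-[(pivaloyloxy)methyl]-1,2,3,4-tetrahydronaphthalene-2-carboxylate F4. Hydrogenolysis of the two benzyl ethers alone (H2, 1 atm, Pd/C, EtOAc) comes back to the route at 25, bypassing 23.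

**Further compounds**
F1 | step 11 | tert-butyl (3R)-4-[5-(benzyloxy)-4-methoxy-2-(4,4,5,5-tetramethyl-1,3,2-dioxaborolan-2-yl)phenyl]-3-[(pivaloyloxy)methyl]butanoate | CC(C)(C)OC(=O)C[C@@H](Cc1cc(OCc2ccccc2)c(OC)cc1B1OC(C)(C)C(C)(C)O1)COC(=O)C(C)(C)C
F2 | step 11 | 4-(benzyloxy)-3-methoxybenzoyl chloride | COc1cc(C(=O)Cl)ccc1OCc1ccccc1
F3 | step 12 | (3R)-4-{5-(benzyloxy)-2-[4-(benzyloxy)-3-methoxybenzoyl]-4-methoxyphenyl}-1-tert-butoxy-3-[(pivaloyloxy)methyl]-1-(trimethylsilyloxy)but-1-ene | CC(C)(C)OC(O[Si](C)(C)C)=C[C@@H](Cc1cc(OCc2ccccc2)c(OC)cc1C(=O)c1ccc(OCc2ccccc2)c(OC)c1)COC(=O)C(C)(C)C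
F4 | step 13 | tert-butyl (1S,2R,3R)-6-(benzyloxy)-1-[4-(benzyloxy)-3-methoxyphenyl]-7-methoxy-3-[(pivaloyloxy)methyl]-1,2,3,4-tetrahydronaphthalene-2-carboxylate | COc1cc([C@H]2c3cc(OC)c(OCc4ccccc4)cc3C[C@@H](COC(=O)C(C)(C)C)[C@@H]2C(=O)OC(C)(C)C)ccc1OCc1ccccc1
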